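## The problem

CNP0299970.1 is a daucane sesquiterpenoid ester: a trans-fused bicyclo[5.3.0]decane in which cyclopentane ring A (C1–C5) and cycloheptenone ring B (C1, C5–C10) share the C1–C5 bond. The locants used throughout are C1 (quaternary, CH3), C2/C3 (CH2), C4 (C(OH)iPr), C5 (ring-fusion CH), C6 (CH–O-anisoyl), C7=C8(CH3), C9 (C=O), C10 (CHOH); β is the face of the C1 methyl group. Five stereocentres are contiguous (1S,4R,5S,6S,10R in these locants): 4-OH and 10-OH are β, H-5 and the C6 ester oxygen are α, so the ring fusion is trans and the C10 hydroxyl lies on the face shielded by the angular methyl group. C1 (quaternary) and C4 (tertiary carbinol) cannot be corrected once made and must be set in a defined relation; C5 and C10 are α to carbonyl groups and C6 can come from a ketone, so these three can be controlled from C1 and C4. Ring B is sensitive: the γ-acyloxy enone can eliminate or ionise, the α-ketol can epimerise or shift, and the C4 hydroxyl is β to C6, so any C6 ketone intermediate can undergo retro-aldol cleavage or dehydration. The enabling feature is that C6 and C9, the two carbonyl-level carbons of ring B, are joined on one side by C5–C1–C10 (a 1,5-relation) and on the other by C7–C8 (a 1,4-relation). Ring B is therefore a masked cycloheptane-1,4-dione, the product expected when a cyclopentane-1,3-dione enol (C6, C5, C9, C8, C7) adds photochemically to an alkene (C1=C10) and the C5–C9 bond is then cleaved by retro-aldol reaction. Ring A is exactly the three-atom tether C4–C3–C2 between the dione α-carbon C5 and the alkene carbon C1, the C10 oxygen is that of an enol ether, and the C4 hydroxyl can hydrogen-bond to the C6 carbonyl and relay its configuration.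

## Retrosynthesis

**22 ⇒ 21 ⇒ 19 ⇒ 18 ⇒ 16 (O–benzyl, C8–CH3, C7=C8).** The C10 hydroxyl is carried as a benzyl ether (21). The C8 methyl is cut at the iodoenone 19 and the C7=C8 double bond is cut back to the saturated ketone 16. Dehydrogenation can only occur toward C8/C7, because C1 on the other side of C9 is quaternary. Leaving methyl and unsaturation to the end makes the C6–C9 segment symmetric. A 4-methylcyclopentane-1,3-dione would give two enol derivatives and hence two constitutional isomers; the unsubstituted dione gives one.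

**16 ⇒ 14 + 15; 14 ⇒ 13 (C6–O acyl, C6–H).** The ester comes from 4-methoxybenzoyl chloride 15 and the 6α-alcohol 14. The alcohol comes from dione 13 by hydride delivery from the C4 hydroxyl, which picks C6 over C9 and sets the 4,6-anti relation. A C6 ketone is preferred to an early C6 alcohol because it is what the key step produces and it keeps C5 epimerisable.

**13 ⇒ 12 ⇒ 11 (key: cut C5–C1 and C9–C10, rejoin C5–C9).** This is the de Mayo retron. It is preferred to closing ring A by aldol reaction or ring B by metathesis because it forms both rings, the quaternary C1 and the C10 oxygen-bearing centre in one operation. Precursor 11 is monocyclic with a single stereocentre (C4). The forward reaction must give the straight (not crossed) adduct, add to one face relative to C4, and fragment cleanly.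

**11 ⇒ 10 ⇒ 8 (O–Si; C5–C9 and the enol carbonate).** The free C4 hydroxyl of 11 is needed only for the photoreaction. Before that it is a triethylsilyl ether (10), because a free 2-(1-hydroxyalkyl)-1,3-dione or its β-hydroxy ketone precursor would undergo retro-aldol cleavage in base. The dione ring is cut at C5–C9 (Dieckmann closure of γ-keto ester 8, enolate 9 trapped as the methyl carbonate).

**8 ⇒ 6 + 7 (C1=C10).** The enol ether comes from the methyl ketone of 6 and the alkoxymethylene ylide from salt 7. This adds C10 with its oxygen already attached, which is preferable to oxidising C10 later from the less hindered α face and so obtaining the wrong epimer.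

**6 ⇒ 4 + 5 (C6–C7).** The γ-keto ester is cut between the acyl carbon C6 and C7 of methyl acrylate 5. An acyl radical from aldehyde 4 is chosen over a carbene-catalysed Stetter reaction because 4 is a 1,6-keto aldehyde and would undergo intramolecular cross-benzoin reaction.

**4 ⇒ 2 ⇒ 1 (C1=C6 of the terpene ring).** The chain C6–C5–C4(OH)(iPr)–C3–C2–C1(CH3) of 4 is the ozonolysis product (through ozonide 3) of silyl ether 2 of (S)-terpinen-4-ol 1. This supplies ten carbons and the C4 stereocentre. The descriptor changes from S to R on the way to 22 only because the CIP priorities change.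

## Roads not taken

**Alternative 1:** (the obvious route) Cut C7=C8 and close ring B by ring-closing metathesis (second-generation Grubbs catalyst, (H2IMes)(PCy3)Cl2Ru=CHPh) of the fully substituted cyclopentane A1 to give 21. This leaves the difficult part unsolved. A1 already contains all five stereocentres, including quaternary C1 flanked by C10 and C5, and they would have to be set by separate additions on a cyclopentane with weak control at C6 and C10. The metathesis must also form a trisubstituted, electron-poor alkene from a 1,1-disubstituted enone and a hindered allylic ester. The chosen plan sets C1 and C10 and builds ring B together from a precursor with one stereocentre.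

**Alternative 2:** Cut C1–C10 and C5–C6: [5+2] cycloaddition of the oxidopyrylium ylide from pyranone A2 with 3-methylcyclopent-2-enone A3 to give oxa-bridged tricycle A4. The oxygen pattern (C6–O, C9=O, C10–O, C8 methyl) and the regiochemistry fit. The stereochemistry does not: suprafacial addition gives a cis ring fusion locked by the bridge, and one bridging oxygen makes C6–O and C10–O cis where the target has them trans. A β,β-disubstituted enone is also a poor partner, the adduct is racemic, and isopropyl addition to the C4 ketone must compete with the enone. The chosen plan gets the trans fusion and the 6α/10β pattern directly.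

**Alternative 3:** Cut C4–C5 as well: intermolecular de Mayo reaction of 3-acetoxycyclopent-2-enone A5 with the acyclic enol ether ketone A6 to cycloheptanedione A7, then intramolecular aldol closure of ring A. Both components are trivial. However, nothing in them is chiral, so absolute configuration has no source. The aldol can start from C5 or C10 (both give five-membered rings), and C4 would be formed last under reversible conditions. In the chosen plan C4 comes from 1 and controls C1 through the hydrogen bond.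

Key step: step 7

Assumption: (S)-(+)-terpinen-4-ol is taken as available in high enantiomeric purity (it is the only source of absolute configuration) and salt 7 as a commercial reagent.

## Route

Step 1
Reactants: 1 (S)-(+)-terpinen-4-ol
Product: 2 triethyl{[(1S)-4-methyl-1-(propan-2-yl)cyclohex-3-en-1-yl]oxy}silane
Conditions: Et3SiOTf, 2,6-lutidine, CH2Cl2, 0 °C
Reagents that add atoms: triethylsilyl trifluoromethanesulfonate, CC[Si](CC)(CC)OS(=O)(=O)C(F)(F)F
Why: Silyl triflate silylation of a hindered tertiary alcohol; the ether blocks retro-aldol cleavage of C4–C5 in the basic steps 4 and 5, and the C4 stereocentre is taken unchanged from the chiral pool.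

Step 2
Reactants: 2 triethyl{[(1S)-4-methyl-1-(propan-2-yl)cyclohex-3-en-1-yl]oxy}silane
Product: 4 (3S)-6-oxo-3-(propan-2-yl)-3-[(triethylsilyl)oxy]heptanal, via secondary ozonide 3 (not isolated)
Conditions: O3, CH2Cl2, −78 °C; then PPh3, −78 °C to rt
Reagents that add atoms: ozone, [O-][O+]=O
Why: Ozonolysis of the only C=C bond with reductive work-up gives the C6 aldehyde and the C1 methyl ketone; C4 is not touched.

Step 3
Reactants: 4 (3S)-6-oxo-3-(propan-2-yl)-3-[(triethylsilyl)oxy]heptanal; 5 methyl acrylate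
Product: 6 methyl (6S)-4,9-dioxo-6-(propan-2-yl)-6-[(triethylsilyl)oxy]decanoate
Conditions: (nBu4N)4[W10O32] (2 mol %), MeCN, 390 nm, rt, degassed
Reagents that add atoms: methyl acrylate (5), C=CC(=O)OC
Why: Decatungstate-photocatalysed hydroacylation: hydrogen abstraction from the aldehyde C–H, Giese addition of the acyl radical to the acrylate and back hydrogen transfer. The neutral radical conditions leave the methyl ketone and silyl ether alone and avoid the aldehyde–ketone benzoin closure that a carbene catalyst would cause.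

Step 4
Reactants: 6 methyl (6S)-4,9-dioxo-6-(propan-2-yl)-6-[(triethylsilyl)oxy]decanoate; 7 [(benzyloxy)methyl]triphenylphosphonium chloride
Product: 8 methyl (6S)-10-(benzyloxy)-9-methyl-4-oxo-6-(propan-2-yl)-6-[(triethylsilyl)oxy]dec-9-enoate (E/Z mixture)
Conditions: 7, KN(SiMe3)2, THF, −78 °C; then 6, −78 to 0 °C
Reagents that add atoms: [(benzyloxy)methyl]triphenylphosphonium chloride (7), [Cl-].C(OCc1ccccc1)[P+](c1ccccc1)(c1ccccc1)c1ccccc1
Why: Wittig alkoxymethylenation; the methyl ketone should react ahead of the C6 ketone, which is flanked by the neopentyl C5, and the ester is inert. The E/Z ratio does not matter because the geometry is lost in step 7.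

Step 5
Reactants: 8 methyl (6S)-10-(benzyloxy)-9-methyl-4-oxo-6-(propan-2-yl)-6-[(triethylsilyl)oxy]dec-9-enoate
Product: 10 2-[(3R)-7-(benzyloxy)-2,6-dimethyl-3-[(triethylsilyl)oxy]hept-6-en-3-yl]-3-oxocyclopent-1-en-1-yl methyl carbonate, via potassium dione enolate 9 (not isolated)
Conditions: KOtBu, THF, 0 °C; then ClCO2Me, −78 to 0 °C
Reagents that add atoms: methyl chloroformate, COC(=O)Cl
Why: Dieckmann-type closure of a γ-keto ester (C5 enolate onto the ester, 5-exo-trig), driven by formation of the dione enolate; O-acylation gives the enol carbonate. The dione ring is symmetric, so only one enol derivative is possible.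

Step 6
Reactants: 10 2-[(3R)-7-(benzyloxy)-2,6-dimethyl-3-[(triethylsilyl)oxy]hept-6-en-3-yl]-3-oxocyclopent-1-en-1-yl methyl carbonate
Product: 11 2-[(3R)-7-(benzyloxy)-3-hydroxy-2,6-dimethylhept-6-en-3-yl]-3-oxocyclopent-1-en-1-yl methyl carbonate
Conditions: HF·pyridine, pyridine, THF, 0 °C
Reagents that add atoms: none
Why: Buffered fluoride cleaves the silyl ether without base, so no alkoxide forms that could attack the enol carbonate. With the enol capped, C5 cannot leave as a carbanion, so the free carbinol is now stable to retro-aldol cleavage.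

Step 7
Reactants: 11 2-[(3R)-7-(benzyloxy)-3-hydroxy-2,6-dimethylhept-6-en-3-yl]-3-oxocyclopent-1-en-1-yl methyl carbonate
Product: 13 10β-(benzyloxy)-4β-hydroxy-1β-methyl-4α-(propan-2-yl)-5αH-bicyclo[5.3.0]decane-6,9-dione, via cyclobutane photoadduct 12 (not isolated)
Conditions: hν (365 nm), degassed hexane/CH2Cl2, high dilution, 0 °C; then K2CO3, MeOH, 0 °C
Reagents that add atoms: none
Why: De Mayo reaction: the triplet of the β-acyloxy enone bonds first from α-carbon C5 to C1 of the tethered enol ether (1,5-closure, rule of five, closing ring A by 5-exo attack) and then from C9 to C10 (closure of the oxygen-stabilised 1,4-diradical to the cyclobutane) to give 12; methanolysis of the tertiary carbonate releases the C9 alkoxide, and strain-driven retro-aldol cleavage of C5–C9 merges the four- and five-membered rings into seven-membered ring B of 13. The closest known reaction type is the intramolecular de Mayo ring expansion of 2-(pent-4-enyl)cyclopentane-1,3-dione enol esters to bicyclo[5.3.0]decane-2,5-diones. Regiochemistry is secured by the three-atom tether C2–C3–C4 and by the enol ether polarity, which places the oxygen-bearing carbon C10 on the enone β-carbon C9. C1 is set relative to C4 by the hydrogen bond O4–H···O=C6, which holds the hydroxyl in the enone plane on the C6 side so that the tether folds over one face with the isopropyl group on the other; this puts the C1 methyl and C4 hydroxyl cis on ring A. C10 is set in the diradical closure, where the benzyloxy group should avoid the carbonate on C9 and end up cis to the C1 methyl; the E/Z mixture converges because the C1–C10 bond rotates freely in the diradical. C5 is set last by protonation of the retro-aldol enolate and, being α to the C6 ketone, should settle in the trans-fused arrangement that keeps C6 trans to the isopropyl group and hydrogen-bonded to the C4 hydroxyl. The step needs the free hydroxyl, a non-polar aprotic solvent and dilution, and the base treatment is kept cold and short to limit retro-aldol opening at C4–C5.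

Step 8
Reactants: 13 10β-(benzyloxy)-4β-hydroxy-1β-methyl-4α-(propan-2-yl)-5αH-bicyclo[5.3.0]decane-6,9-dione
Product: 14 10β-(benzyloxy)-4β,6α-dihydroxy-1β-methyl-4α-(propan-2-yl)-5αH-bicyclo[5.3.0]decan-9-one
Conditions: Me4NBH(OAc)3, MeCN/AcOH, −20 °C
Reagents that add atoms: none
Why: Evans–Saksena hydroxyl-directed reduction: the borohydride bound to the C4 oxygen delivers hydride to the β face of C6 only, giving the 4,6-anti diol (6α-OH). The C9 ketone has no free hydroxyl nearby and is not reduced.

Step 9
Reactants: 14 10β-(benzyloxy)-4β,6α-dihydroxy-1β-methyl-4α-(propan-2-yl)-5αH-bicyclo[5.3.0]decan-9-one; 15 4-methoxybenzoyl chloride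
Product: 16 10β-(benzyloxy)-4β-hydroxy-6α-(4-methoxybenzoyloxy)-1β-methyl-4α-(propan-2-yl)-5αH-bicyclo[5.3.0]decan-9-one
Conditions: 15, DMAP, Et3N, CH2Cl2, rt
Reagents that add atoms: 4-methoxybenzoyl chloride (15), COc1ccc(cc1)C(Cl)=O
Why: DMAP-catalysed acylation of the secondary C6 alcohol; the tertiary C4 alcohol does not react.

Step 10
Reactants: 16 10β-(benzyloxy)-4β-hydroxy-6α-(4-methoxybenzoyloxy)-1β-methyl-4α-(propan-2-yl)-5αH-bicyclo[5.3.0]decan-9-one
Product: 18 10β-(benzyloxy)-4β-hydroxy-6α-(4-methoxybenzoyloxy)-1β-methyl-4α-(propan-2-yl)-5αH-bicyclo[5.3.0]dec-7-en-9-one, via dilithium enolate 17 (not isolated)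
Conditions: LiN(SiMe3)2 (2.3 equiv), THF, −78 °C; then PhS(Cl)=NtBu, −78 °C
Reagents that add atoms: none
Why: Mukaiyama dehydrogenation: kinetic deprotonation at the C8 methylene (the C10 methine is alkoxy-substituted and neopentyl), sulfenylation by the sulfinimidoyl chloride and syn-elimination. Only C7=C8 can form because C1 carries no hydrogen.

Step 11
Reactants: 18 10β-(benzyloxy)-4β-hydroxy-6α-(4-methoxybenzoyloxy)-1β-methyl-4α-(propan-2-yl)-5αH-bicyclo[5.3.0]dec-7-en-9-one
Product: 19 10β-(benzyloxy)-4β-hydroxy-8-iodo-6α-(4-methoxybenzoyloxy)-1β-methyl-4α-(propan-2-yl)-5αH-bicyclo[5.3.0]dec-7-en-9-one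
Conditions: I2, pyridine, CH2Cl2, rt, dark
Reagents that add atoms: iodine, II
Why: α-Iodination of a cyclic enone by pyridine conjugate addition, iodination of the enolate and elimination; it places the handle on C8 only.

Step 12
Reactants: 19 10β-(benzyloxy)-4β-hydroxy-8-iodo-6α-(4-methoxybenzoyloxy)-1β-methyl-4α-(propan-2-yl)-5αH-bicyclo[5.3.0]dec-7-en-9-one; 20 methylzinc chloride
Product: 21 10β-(benzyloxy)-4β-hydroxy-6α-(4-methoxybenzoyloxy)-1β,8-dimethyl-4α-(propan-2-yl)-5αH-bicyclo[5.3.0]dec-7-en-9-one
Conditions: MeZnCl (excess), Pd(PPh3)4 (5 mol %), THF, 0 °C to rt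
Reagents that add atoms: methylzinc chloride (20), C[Zn]Cl
Why: Negishi methylation of an α-iodoenone; it runs at or below room temperature, where oxidative addition to the C–I bond should outrun ionisation of the allylic C6 ester.

Step 13
Reactants: 21 10β-(benzyloxy)-4β-hydroxy-6α-(4-methoxybenzoyloxy)-1β,8-dimethyl-4α-(propan-2-yl)-5αH-bicyclo[5.3.0]dec-7-en-9-one
Product: 22 4β,10β-dihydroxy-6α-(4-methoxybenzoyloxy)dauc-7-en-9-one (CNP0299970.1)
Conditions: BCl3, pentamethylbenzene, CH2Cl2, −78 °C
Reagents that add atoms: none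
Why: Lewis-acid debenzylation with a non-basic cation scavenger; the low temperature should spare the enone, the aryl methyl ether and the tertiary alcohol, and C10 is not epimerised under non-basic conditions.

## Compound list

1 | (S)-(+)-terpinen-4-ol, (1S)-4-methyl-1-(propan-2-yl)cyclohex-3-en-1-ol | CC1=CC[C@](O)(C(C)C)CC1 | starting material
2 | triethyl{[(1S)-4-methyl-1-(propan-2-yl)cyclohex-3-en-1-yl]oxy}silane | CC1=CC[C@](O[Si](CC)(CC)CC)(C(C)C)CC1 | intermediate
3 | secondary ozonide (1,2,4-trioxolane) of 2, mixture of diastereomers at the trioxolane carbons | CC12CC[C@@](O[Si](CC)(CC)CC)(C(C)C)CC(O1)OO2 | intermediate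
4 | (3S)-6-oxo-3-(propan-2-yl)-3-[(triethylsilyl)oxy]heptanal | O=CC[C@](O[Si](CC)(CC)CC)(C(C)C)CCC(C)=O | intermediate
5 | methyl acrylate | C=CC(=O)OC | starting material
6 | methyl (6S)-4,9-dioxo-6-(propan-2-yl)-6-[(triethylsilyl)oxy]decanoate | COC(=O)CCC(=O)C[C@](O[Si](CC)(CC)CC)(C(C)C)CCC(C)=O | intermediate
7 | [(benzyloxy)methyl]triphenylphosphonium chloride | [Cl-].C(OCc1ccccc1)[P+](c1ccccc1)(c1ccccc1)c1ccccc1 | starting material
8 | methyl (6S)-10-(benzyloxy)-9-methyl-4-oxo-6-(propan-2-yl)-6-[(triethylsilyl)oxy]dec-9-enoate (E/Z mixture) | COC(=O)CCC(=O)C[C@](O[Si](CC)(CC)CC)(C(C)C)CCC(C)=COCc1ccccc1 | intermediate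
9 | potassium enolate of 2-[(3R)-7-(benzyloxy)-2,6-dimethyl-3-[(triethylsilyl)oxy]hept-6-en-3-yl]cyclopentane-1,3-dione | [K+].[O-]C1=C(C(=O)CC1)[C@](O[Si](CC)(CC)CC)(C(C)C)CCC(C)=COCc1ccccc1 | intermediate
10 | 2-[(3R)-7-(benzyloxy)-2,6-dimethyl-3-[(triethylsilyl)oxy]hept-6-en-3-yl]-3-oxocyclopent-1-en-1-yl methyl carbonate | COC(=O)OC1=C(C(=O)CC1)[C@](O[Si](CC)(CC)CC)(C(C)C)CCC(C)=COCc1ccccc1 | intermediate
11 | 2-[(3R)-7-(benzyloxy)-3-hydroxy-2,6-dimethylhept-6-en-3-yl]-3-oxocyclopent-1-en-1-yl methyl carbonate | COC(=O)OC1=C(C(=O)CC1)[C@](O)(C(C)C)CCC(C)=COCc1ccccc1 | intermediate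
12 | cyclobutane photoadduct of 11 (bonds C5–C1 and C9–C10; C9 bears OCO2Me; 10-benzyloxy and 1-methyl cis on the four-membered ring; cyclopentanone and ring A on opposite faces of it) | O=C2CC[C@]4(OC(=O)OC)[C@H](OCc1ccccc1)[C@@]3(C)CC[C@@](O)(C(C)C)[C@]234 | intermediate
13 | 10β-(benzyloxy)-4β-hydroxy-1β-methyl-4α-(propan-2-yl)-5αH-bicyclo[5.3.0]decane-6,9-dione | O=C2CCC(=O)[C@H](OCc1ccccc1)[C@@]3(C)CC[C@@](O)(C(C)C)[C@H]23 | intermediate
14 | 10β-(benzyloxy)-4β,6α-dihydroxy-1β-methyl-4α-(propan-2-yl)-5αH-bicyclo[5.3.0]decan-9-one | O[C@H]2CCC(=O)[C@H](OCc1ccccc1)[C@@]3(C)CC[C@@](O)(C(C)C)[C@H]23 | intermediate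
15 | 4-methoxybenzoyl chloride | COc1ccc(cc1)C(Cl)=O | starting material
16 | 10β-(benzyloxy)-4β-hydroxy-6α-(4-methoxybenzoyloxy)-1β-methyl-4α-(propan-2-yl)-5αH-bicyclo[5.3.0]decan-9-one | COc1ccc(cc1)C(=O)O[C@H]2CCC(=O)[C@H](OCc4ccccc4)[C@@]3(C)CC[C@@](O)(C(C)C)[C@H]23 | intermediate
17 | dilithium C8(9)-enolate C4-alkoxide of 16 | [Li+].[Li+].COc1ccc(cc1)C(=O)O[C@H]2CC=C([O-])[C@H](OCc4ccccc4)[C@@]3(C)CC[C@@]([O-])(C(C)C)[C@H]23 | intermediate
18 | 10β-(benzyloxy)-4β-hydroxy-6α-(4-methoxybenzoyloxy)-1β-methyl-4α-(propan-2-yl)-5αH-bicyclo[5.3.0]dec-7-en-9-one | COc1ccc(cc1)C(=O)O[C@H]2C=CC(=O)[C@H](OCc4ccccc4)[C@@]3(C)CC[C@@](O)(C(C)C)[C@H]23 | intermediate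
19 | 10β-(benzyloxy)-4β-hydroxy-8-iodo-6α-(4-methoxybenzoyloxy)-1β-methyl-4α-(propan-2-yl)-5αH-bicyclo[5.3.0]dec-7-en-9-one | COc1ccc(cc1)C(=O)O[C@H]2C=C(I)C(=O)[C@H](OCc4ccccc4)[C@@]3(C)CC[C@@](O)(C(C)C)[C@H]23 | intermediate
20 | methylzinc chloride | C[Zn]Cl | starting material
21 | 10β-(benzyloxy)-4β-hydroxy-6α-(4-methoxybenzoyloxy)-1β,8-dimethyl-4α-(propan-2-yl)-5αH-bicyclo[5.3.0]dec-7-en-9-one | COc1ccc(cc1)C(=O)O[C@H]2C=C(C)C(=O)[C@H](OCc4ccccc4)[C@@]3(C)CC[C@@](O)(C(C)C)[C@H]23 | intermediate
22 | 4β,10β-dihydroxy-6α-(4-methoxybenzoyloxy)dauc-7-en-9-one (CNP0299970.1) | COc1ccc(C(=O)O[C@H]2C=C(C)C(=O)[C@H](O)[C@@]3(C)CC[C@@](O)(C(C)C)[C@H]23)cc1 | target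

## Step count and risks

Total steps: 13. Longest linear sequence: 13 (1 to 22; 5, 7, 15 and 20 are bought).

**Step 7 (key).** Most likely failure: stereochemical leakage at C10. The 1,4-diradical can close with the benzyloxy group on either face of the new four-membered ring (the methyl on C1 and the carbonate on C9 are of similar size), and the basic fragmentation can epimerise this α-alkoxy ketone centre further. Fallback, from 11 back to 18: the C10 epimer of 13, 10α-(benzyloxy)-4β-hydroxy-1β-methyl-4α-(propan-2-yl)-5αH-bicyclo[5.3.0]decane-6,9-dione F1, is carried (alone or mixed with 13) through steps 8–10. This gives the 6α-alcohol F2, the 4-methoxybenzoate F3 and the 10α-benzyloxy enone F4. Once C7=C8 is in place, C10–H is the only α-hydrogen of the ketone. Deprotonation with LiN(SiMe3)2 (THF, −78 °C) gives the cross-conjugated dilithium enolate F5. Kinetic protonation (AcOH, −78 °C) should come from the α face, anti to the axial C1 methyl, and gives 18. Both epimers converge here.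

**Step 5.** Most likely failure: loss of triethylsilanolate from the C5 enolate (E1cB, giving the C4=C5 enone) or slow C–C bond formation at the neopentyl C5, in competition with the Claisen closure. Fallback, from 8 back to 10: saponification (LiOH, THF/H2O) gives the 4-oxo acid F6. Esterification (C6F5OH, EDC, CH2Cl2) gives the pentafluorophenyl ester F7. Ring closure by soft enolisation (MgBr2·OEt2, iPr2NEt, CH2Cl2, rt), in which a magnesium enolate is acylated by the active ester without alkoxide base, gives the free dione 2-[(3R)-7-(benzyloxy)-2,6-dimethyl-3-[(triethylsilyl)oxy]hept-6-en-3-yl]cyclopentane-1,3-dione F8. O-Acylation (ClCO2Me, Et3N, CH2Cl2, 0 °C) gives 10.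

**Step 4.** Most likely failure: poor chemoselectivity. The ylide may also attack the C6 ketone or act as a base on the 1,4-keto ester. Fallback, from 6 back to 10: reverse the order. Dieckmann closure of 6 (KOtBu, THF) gives the dione 2-[(3R)-2-methyl-6-oxo-3-[(triethylsilyl)oxy]heptan-3-yl]cyclopentane-1,3-dione F9, whose enolate is inert to ylides. F9 is treated with an excess of the ylide from 7; the first equivalent deprotonates the dione, so only the methyl ketone is converted. Quenching the resulting enolate 9 with ClCO2Me gives 10.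

**Step 13.** Most likely failure: Lewis-acid damage, namely ionisation of the tertiary C4 alcohol or the allylic C6 ester, or cleavage of the aryl methyl ether. Fallback, from 16 back to 22: the benzyl ether is removed before the enone exists. Hydrogenolysis of 16 (H2, Pd(OH)2/C, EtOAc) gives the ketol 4β,10β-dihydroxy-6α-(4-methoxybenzoyloxy)-1β-methyl-4α-(propan-2-yl)-5αH-bicyclo[5.3.0]decan-9-one F10. Silylation of the secondary hydroxyl (Et3SiOTf, 2,6-lutidine, −78 °C) gives the 10β-triethylsilyl ether F11. Steps 10–12 applied to F11 give the enone F12, the 8-iodoenone F13 and the 8-methyl enone F14. HF·pyridine in THF then releases 22.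

## Further compounds

F1 | step 7 | 10α-(benzyloxy)-4β-hydroxy-1β-methyl-4α-(propan-2-yl)-5αH-bicyclo[5.3.0]decane-6,9-dione | O=C2CCC(=O)[C@@H](OCc1ccccc1)[C@@]3(C)CC[C@@](O)(C(C)C)[C@H]23
F2 | step 7 | 10α-(benzyloxy)-4β,6α-dihydroxy-1β-methyl-4α-(propan-2-yl)-5αH-bicyclo[5.3.0]decan-9-one | O[C@H]2CCC(=O)[C@@H](OCc1ccccc1)[C@@]3(C)CC[C@@](O)(C(C)C)[C@H]23
F3 | step 7 | 10α-(benzyloxy)-4β-hydroxy-6α-(4-methoxybenzoyloxy)-1β-methyl-4α-(propan-2-yl)-5αH-bicyclo[5.3.0]decan-9-one | COc1ccc(cc1)C(=O)O[C@H]2CCC(=O)[C@@H](OCc4ccccc4)[C@@]3(C)CC[C@@](O)(C(C)C)[C@H]23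
F4 | step 7 | 10α-(benzyloxy)-4β-hydroxy-6α-(4-methoxybenzoyloxy)-1β-methyl-4α-(propan-2-yl)-5αH-bicyclo[5.3.0]dec-7-en-9-one | COc1ccc(cc1)C(=O)O[C@H]2C=CC(=O)[C@@H](OCc4ccccc4)[C@@]3(C)CC[C@@](O)(C(C)C)[C@H]23
F5 | step 7 | dilithium C9(10)-enolate C4-alkoxide of 18 and F4 | [Li+].[Li+].COc1ccc(cc1)C(=O)O[C@H]2C=CC([O-])=C(OCc4ccccc4)[C@@]3(C)CC[C@@]([O-])(C(C)C)[C@H]23
F6 | step 5 | (6S)-10-(benzyloxy)-9-methyl-4-oxo-6-(propan-2-yl)-6-[(triethylsilyl)oxy]dec-9-enoic acid | OC(=O)CCC(=O)C[C@](O[Si](CC)(CC)CC)(C(C)C)CCC(C)=COCc1ccccc1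
F7 | step 5 | pentafluorophenyl (6S)-10-(benzyloxy)-9-methyl-4-oxo-6-(propan-2-yl)-6-[(triethylsilyl)oxy]dec-9-enoate | O=C(CCC(=O)C[C@](O[Si](CC)(CC)CC)(C(C)C)CCC(C)=COCc1ccccc1)Oc2c(F)c(F)c(F)c(F)c2F
F8 | step 5 | 2-[(3R)-7-(benzyloxy)-2,6-dimethyl-3-[(triethylsilyl)oxy]hept-6-en-3-yl]cyclopentane-1,3-dione (enol form) | OC1=C(C(=O)CC1)[C@](O[Si](CC)(CC)CC)(C(C)C)CCC(C)=COCc1ccccc1
F9 | step 4 | 2-[(3R)-2-methyl-6-oxo-3-[(triethylsilyl)oxy]heptan-3-yl]cyclopentane-1,3-dione (enol form) | OC1=C(C(=O)CC1)[C@](O[Si](CC)(CC)CC)(C(C)C)CCC(C)=O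
F10 | step 13 | 4β,10β-dihydroxy-6α-(4-methoxybenzoyloxy)-1β-methyl-4α-(propan-2-yl)-5αH-bicyclo[5.3.0]decan-9-one | COc1ccc(cc1)C(=O)O[C@H]2CCC(=O)[C@H](O)[C@@]3(C)CC[C@@](O)(C(C)C)[C@H]23
F11 | step 13 | 4β-hydroxy-6α-(4-methoxybenzoyloxy)-1β-methyl-4α-(propan-2-yl)-10β-[(triethylsilyl)oxy]-5αH-bicyclo[5.3.0]decan-9-one | COc1ccc(cc1)C(=O)O[C@H]2CCC(=O)[C@H](O[Si](CC)(CC)CC)[C@@]3(C)CC[C@@](O)(C(C)C)[C@H]23
F12 | step 13 | 4β-hydroxy-6α-(4-methoxybenzoyloxy)-1β-methyl-4α-(propan-2-yl)-10β-[(triethylsilyl)oxy]-5αH-bicyclo[5.3.0]dec-7-en-9-one | COc1ccc(cc1)C(=O)O[C@H]2C=CC(=O)[C@H](O[Si](CC)(CC)CC)[C@@]3(C)CC[C@@](O)(C(C)C)[C@H]23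
F13 | step 13 | 4β-hydroxy-8-iodo-6α-(4-methoxybenzoyloxy)-1β-methyl-4α-(propan-2-yl)-10β-[(triethylsilyl)oxy]-5αH-bicyclo[5.3.0]dec-7-en-9-one | COc1ccc(cc1)C(=O)O[C@H]2C=C(I)C(=O)[C@H](O[Si](CC)(CC)CC)[C@@]3(C)CC[C@@](O)(C(C)C)[C@H]23
F14 | step 13 | 4β-hydroxy-6α-(4-methoxybenzoyloxy)-1β,8-dimethyl-4α-(propan-2-yl)-10β-[(triethylsilyl)oxy]-5αH-bicyclo[5.3.0]dec-7-en-9-one | COc1ccc(cc1)C(=O)O[C@H]2C=C(C)C(=O)[C@H](O[Si](CC)(CC)CC)[C@@]3(C)CC[C@@](O)(C(C)C)[C@H]23
A1 | alternative 1 | metathesis precursor: ring A cyclopentane carrying the C6 vinyl carbinol 4-methoxybenzoate on C5 and the C10 benzyloxy isopropenyl ketone on C1 | C=C[C@H](OC(=O)c1ccc(OC)cc1)[C@H]2[C@](O)(C(C)C)CC[C@]2(C)[C@@H](OCc3ccccc3)C(=O)C(C)=C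
A2 | alternative 2 | 6-acetoxy-4-methyl-2H-pyran-3(6H)-one (racemic) | CC(=O)OC1C=C(C)C(=O)CO1
A3 | alternative 2 | 3-methylcyclopent-2-en-1-one | CC1=CC(=O)CC1
A4 | alternative 2 | oxa-bridged cis-fused [5+2] cycloadduct (racemic; relative configuration at the ring fusion shown, bridgeheads unassigned) | CC1=CC2OC(C1=O)[C@@]3(C)CCC(=O)[C@@H]23
A5 | alternative 3 | 3-acetoxycyclopent-2-en-1-one | CC(=O)OC1=CC(=O)CC1
A6 | alternative 3 | 7-(benzyloxy)-2,6-dimethylhept-6-en-3-one (E/Z mixture) | CC(C)C(=O)CCC(C)=COCc1ccccc1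
A7 | alternative 3 | 7-(benzyloxy)-6-methyl-6-(4-methyl-3-oxopentyl)cycloheptane-1,4-dione (racemic) | O=C1CCC(=O)C(OCc2ccccc2)C(C)(CCC(=O)C(C)C)C1
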